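## Retrosynthetic overview

1. The target comes from triene alcohol 21 by two late oxirane closures: C3–C4 directed by C2–OH, and C10–C11 by Shi epoxidation. Compound 21 comes from α-methylene-γ-lactone 16 by lactol allylboration (C8–C9), double angeloylation and cross-metathesis.
2. Compound 16 comes from the cis-fused α-methyl lactone 14 (temporary ring B: O, C1, C6, C7, C8). Its bought C7 stereocentre relays its information to ring A and is then erased as C7=C14.
3. Compound 14 comes from cyclohexenone 12 (ring A). Compound 12 comes from acyclic ketone 5 (unit C6–C1–C2) and 3-(trimethylsilyl)but-3-en-2-one 9 (unit C5–C4–C3–C15). C5–C6 and C2–C3 are made together in a Michael/aldol/Peterson [3+3] annulation.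
4. Enabling feature: the C1 carbinol of ring A lies between C2 and C6, so at the ketone level C1 makes both neighbours nucleophilic. The C3–C4 oxirane with its C15 methyl is a masked methyl vinyl ketone (C5 and C3 electrophilic), and SiMe3 on C4 fixes the alkene at C3=C4.
5. Order of ring formation: ring A (step 6), lactone ring B (step 7, opened in steps 9–10), ring-A oxirane (step 14), side-chain oxirane (step 15).

Key step: step 6

Assumption: C1–C15 are the bisabolane locants of the target and are used for all intermediates (C1 ring CH–O-angelate, C2 CHOH, C3/C4 ring oxirane with the C15 methyl on C3, C5 ring CH2, C6 ring CH, C7=C14 methylidene, C8 CH–O-angelate, C9 CH2, C10/C11 side-chain oxirane).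

## Route

Step 1
Reactants: 1 dimethyl (2S)-2-methylbutanedioate
Product: 2 (3S)-4-methoxy-3-methyl-4-oxobutanoic acid
Conditions: LiOH·H2O (1.0 equiv), THF/H2O, 0 °C; then 1 M HCl
Reagents that add atoms: lithium hydroxide [Li+].[OH-]
Why: Saponification is sterically differentiated, because hydroxide attacks the ester on the unbranched CH2 (the C1 carbonyl) faster than the α-branched C8 ester, and the C7 stereocentre is not touched at 0 °C.

Step 2
Reactants: 2 (3S)-4-methoxy-3-methyl-4-oxobutanoic acid
Product: 4 methyl (2S)-5-diazo-2-methyl-4-oxopentanoate, via mixed carbonic anhydride 3 (not isolated)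
Conditions: i-BuOCOCl, N-methylmorpholine, THF, −20 °C; then CH2N2, Et2O, 0 °C
Reagents that add atoms: diazomethane C=[N+]=[N-]
Why: Acylation of diazomethane by the mixed carbonic anhydride (first stage of the Arndt–Eistert sequence) adds C2 under conditions that do not enolise C7.

Step 3
Reactants: 4 methyl (2S)-5-diazo-2-methyl-4-oxopentanoate
Product: 5 methyl (2S)-5-[(4-methoxybenzyl)oxy]-2-methyl-4-oxopentanoate
Conditions: 4-MeOC6H4CH2OH, Rh2(OAc)4 (1 mol %), CH2Cl2, rt
Reagents that add atoms: 4-methoxybenzyl alcohol COc1ccc(CO)cc1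
Why: Rhodium-carbenoid O–H insertion converts the diazoketone directly into the α-alkoxy ketone and so installs the C2 oxygen together with its protecting group.

Step 4
Reactants: 6 (1-bromoethenyl)trimethylsilane
Product: 8 3-(trimethylsilyl)but-3-en-2-ol (racemic), via silylvinyl Grignard reagent 7 (not isolated)
Conditions: Mg, THF, reflux; then CH3CHO, 0 °C
Reagents that add atoms: acetaldehyde CC=O
Why: Grignard addition of the α-silylvinyl nucleophile to acetaldehyde gives a carbinol centre that is lost in the next step, so the racemate is used.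

Step 5
Reactants: 8 3-(trimethylsilyl)but-3-en-2-ol
Product: 9 3-(trimethylsilyl)but-3-en-2-one
Conditions: Dess–Martin periodinane, CH2Cl2, 0 °C → rt
Reagents that add atoms: none
Why: Dess–Martin oxidation of the allylic alcohol is mild enough to leave the vinylsilane and the polymerisable enone intact.

Step 6
Reactants: 5 methyl (2S)-5-[(4-methoxybenzyl)oxy]-2-methyl-4-oxopentanoate; 9 3-(trimethylsilyl)but-3-en-2-one
Product: 12 methyl (2S)-2-{(1S,3S)-3-[(4-methoxybenzyl)oxy]-4-methyl-2-oxocyclohex-4-en-1-yl}propanoate, via Michael adduct 10 (not isolated), via aldol adduct 11 (not isolated)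
Conditions: LiN(i-Pr)2 (1.05 equiv), THF, −78 °C; 9, −78 °C; KOt-Bu (1.0 equiv), −78 → −20 °C; AcOH, −78 °C
Reagents that add atoms: none
Why: Proposed new method: the kinetic lithium enolate of 5 (deprotonated at C6, away from the alkoxy-bearing C2) adds to the α-silyl enone 9 in a Michael addition to give 10 as its silicon-stabilised enolate (C5–C6 bond), amine-mediated proton transfer then engages the more acidic C2–H, and the C2 enolate closes onto the C3 ketone in a 6-(enolendo)-exo-trig aldol addition (C2–C3 bond, 11). The potassium β-oxidosilane of 11 collapses by syn-Peterson elimination, which places the ring alkene at C3=C4 only and expels Me3SiOK. The closest known reaction types are the Michael addition of regiodefined enolates to α-silyl vinyl ketones in Robinson-type annulation and the addition of carbon nucleophiles to α-silyl ketones followed by Peterson olefination, and what is new is their merger through the α′-enolate of the donor ketone. All aldol additions (including the Robinson mode, C15 onto C1) and the C4 epimers equilibrate, and only the adduct with oxygen and silicon cis on the new ring can leave the equilibrium, so the mixture should be funnelled into one constitution. C6 is set in the Michael step by the bought C7 centre, since with C7–H eclipsing the enolate (allylic 1,3-strain) the acceptor approaches anti to the CO2Me group, and C6–H, afterwards the least acidic α-hydrogen, should not be exchanged. C2 is set on the cold acetic acid quench by protonation of the dienolate of 12 at its α-carbon from the face opposite the pseudoaxial C6 substituent, which gives the 2,6-cis ketone and keeps the alkene out of conjugation.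

Step 7
Reactants: 12 methyl (2S)-2-{(1S,3S)-3-[(4-methoxybenzyl)oxy]-4-methyl-2-oxocyclohex-4-en-1-yl}propanoate
Product: 14 (3S,3aS,7S,7aR)-7-[(4-methoxybenzyl)oxy]-3,6-dimethyl-3a,4,7,7a-tetrahydro-1-benzofuran-2(3H)-one, via hydroxy ester 13 (not isolated)
Conditions: LiBH(s-Bu)3, THF, −78 °C → rt; H2O
Reagents that add atoms: none
Why: Ketone reduction with a bulky trialkylborohydride delivers hydride from the equatorial direction, anti to the C2 and C6 substituents, so the C1 oxygen becomes axial and cis to both neighbours; the lithium alkoxide of 13 then closes the cis-fused γ-lactone by 5-exo-trig acyl substitution, after which the exo-methyl lactone is freed from minor isomers by chromatography.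

Step 8
Reactants: 14 (3S,3aS,7S,7aR)-7-[(4-methoxybenzyl)oxy]-3,6-dimethyl-3a,4,7,7a-tetrahydro-1-benzofuran-2(3H)-one
Product: 16 (3aS,7S,7aR)-7-[(4-methoxybenzyl)oxy]-6-methyl-3-methylidene-3a,4,7,7a-tetrahydro-1-benzofuran-2(3H)-one, via α-bromo lactone 15 (not isolated)
Conditions: LiN(i-Pr)2, THF, −78 °C; BrCH2CH2Br; then DBU, toluene, 80 °C
Reagents that add atoms: none
Why: α-Bromination of the lactone enolate on the convex face puts bromine cis to H-6, so the only antiperiplanar hydrogens for the E2 dehydrobromination are those of the C14 methyl group; the exocyclic C7=C14 alkene results and the auxiliary C7 stereocentre disappears.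

Step 9
Reactants: 16 (3aS,7S,7aR)-7-[(4-methoxybenzyl)oxy]-6-methyl-3-methylidene-3a,4,7,7a-tetrahydro-1-benzofuran-2(3H)-one
Product: 17 the corresponding lactol, (3aS,7S,7aR)-7-[(4-methoxybenzyl)oxy]-6-methyl-3-methylidene-2,3,3a,4,7,7a-hexahydro-1-benzofuran-2-ol (anomers)
Conditions: i-Bu2AlH (1.1 equiv), CH2Cl2, −78 °C; H2O
Reagents that add atoms: none
Why: This is a partial lactone reduction in which the aluminium hemiacetal formed by 1,2-addition is stable at −78 °C, so the reaction stops at the lactol.

Step 10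
Reactants: 17 lactol
Product: 18 (1R,2S,6S)-6-[(3S)-3-hydroxyhexa-1,5-dien-2-yl]-2-[(4-methoxybenzyl)oxy]-3-methylcyclohex-3-en-1-ol
Conditions: (−)-Ipc2B(allyl), Et2O, −78 °C; then NaOH, H2O2
Reagents that add atoms: (−)-B-allyldiisopinocampheylborane, from (+)-α-pinene C=CCB(C1CC2CC(C1C)C2(C)C)C1CC2CC(C1C)C2(C)C
Why: Brown asymmetric allylboration of the hydroxy enal in equilibrium with 17 proceeds through a chair transition state, and the reagent made from (+)-α-pinene gives the S carbinol with aldehydes whose substituent outranks allyl, which sets C8 under reagent control and frees C1–OH.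

Step 11
Reactants: 18 (1R,2S,6S)-6-[(3S)-3-hydroxyhexa-1,5-dien-2-yl]-2-[(4-methoxybenzyl)oxy]-3-methylcyclohex-3-en-1-ol
Product: 19 the 1,8-bis[(Z)-2-methylbut-2-enoate] (bis-angelate) of 18
Conditions: angelic acid, 2,4,6-Cl3C6H2COCl, Et3N, toluene, rt; then 18, 80 °C
Reagents that add atoms: angelic acid C/C=C(/C)C(=O)O
Why: Yamaguchi-type acylation by the mixed anhydride without a nucleophilic catalyst esterifies C1–OH and C8–OH in one operation and avoids the addition–elimination path that turns angelates into tiglates, while C2–O stays protected.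

Step 12
Reactants: 19 bis-angelate
Product: 20 bis-angelate with the (3S)-6-methylhepta-1,5-dien-2-yl side chain (prenyl at C9)
Conditions: 2-methylbut-2-ene (excess), second-generation Grubbs catalyst (5 mol %), CH2Cl2, 40 °C
Reagents that add atoms: 2-methylbut-2-ene CC=C(C)C
Why: Olefin cross-metathesis exchanges only the monosubstituted alkene, because the 1,1-disubstituted C7=C14, the trisubstituted C3=C4 and the angelate alkenes do not react, and so turns allyl into prenyl.

Step 13
Reactants: 20 prenyl bis-angelate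
Product: 21 (1R,2S,6S,8S)-1,8-bis(angeloyloxy)bisabola-3,7(14),10-trien-2-ol
Conditions: DDQ, CH2Cl2/pH 7 buffer, 0 °C
Reagents that add atoms: none
Why: Oxidative cleavage of the 4-methoxybenzyl ether by hydride abstraction is neutral, so esters, alkenes and the Z geometry survive and no acyl shift from O1 to O2 is triggered.

Step 14
Reactants: 21 triene alcohol
Product: 22 (1R,2R,3R,4S,6S,8S)-1,8-bis(angeloyloxy)-3,4-epoxybisabola-7(14),10-dien-2-ol
Conditions: VO(acac)2 (5 mol %), t-BuOOH, CH2Cl2, 0 °C
Reagents that add atoms: tert-butyl hydroperoxide CC(C)(C)OO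
Why: Hydroxyl-directed vanadium-catalysed epoxidation delivers oxygen to C3=C4 on the face of the allylic C2–OH, which sets C3 and C4 cis to C2–O and leaves the remote alkenes untouched.

Step 15
Reactants: 22 epoxy alcohol
Product: 23 target, (1R,2R,3R,4S,6S,8S,10R)-1,8-bis(angeloyloxy)-3,4:10,11-diepoxybisabol-7(14)-en-2-ol
Conditions: D-fructose-derived Shi ketone (30 mol %), KHSO5, K2CO3, Bu4NHSO4, MeCN/dimethoxymethane/aq. buffer, 0 °C
Reagents that add atoms: potassium peroxymonosulfate [K+].OOS(=O)(=O)[O-]
Why: In the Shi asymmetric epoxidation the chiral dioxirane reacts only with the electron-rich trisubstituted C10=C11 alkene through the spiro transition state, and the D-fructose-derived ketone gives the 10R oxirane.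

## Compound list

1 | dimethyl (2S)-2-methylbutanedioate | COC(=O)[C@@H](C)CC(=O)OC | starting material
2 | (3S)-4-methoxy-3-methyl-4-oxobutanoic acid | COC(=O)[C@@H](C)CC(=O)O | intermediate
3 | mixed isobutyl carbonic anhydride of 2 | COC(=O)[C@@H](C)CC(=O)OC(=O)OCC(C)C | intermediate
4 | methyl (2S)-5-diazo-2-methyl-4-oxopentanoate | COC(=O)[C@@H](C)CC(=O)C=[N+]=[N-] | intermediate
5 | methyl (2S)-5-[(4-methoxybenzyl)oxy]-2-methyl-4-oxopentanoate | COC(=O)[C@@H](C)CC(=O)COCc1ccc(OC)cc1 | intermediate
6 | (1-bromoethenyl)trimethylsilane | C=C(Br)[Si](C)(C)C | starting material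
7 | [1-(trimethylsilyl)ethenyl]magnesium bromide | C=C([Mg]Br)[Si](C)(C)C | intermediate
8 | 3-(trimethylsilyl)but-3-en-2-ol (racemic) | CC(O)C(=C)[Si](C)(C)C | intermediate
9 | 3-(trimethylsilyl)but-3-en-2-one | CC(=O)C(=C)[Si](C)(C)C | intermediate
10 | methyl (2S,3S)-5-[(4-methoxybenzyl)oxy]-2-methyl-4-oxo-3-[3-oxo-2-(trimethylsilyl)butyl]pentanoate (C4 epimers) | COC(=O)[C@@H](C)[C@H](CC([Si](C)(C)C)C(C)=O)C(=O)COCc1ccc(OC)cc1 | intermediate
11 | methyl (2S)-2-{(1S)-4-hydroxy-3-[(4-methoxybenzyl)oxy]-4-methyl-2-oxo-5-(trimethylsilyl)cyclohexyl}propanoate (equilibrating C2/C3/C4 isomers) | COC(=O)[C@@H](C)[C@@H]1CC([Si](C)(C)C)C(C)(O)C(OCc2ccc(OC)cc2)C1=O | intermediate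
12 | methyl (2S)-2-{(1S,3S)-3-[(4-methoxybenzyl)oxy]-4-methyl-2-oxocyclohex-4-en-1-yl}propanoate | COC(=O)[C@@H](C)[C@@H]1CC=C(C)[C@H](OCc2ccc(OC)cc2)C1=O | intermediate
13 | methyl (2S)-2-{(1S,2R,3S)-2-hydroxy-3-[(4-methoxybenzyl)oxy]-4-methylcyclohex-4-en-1-yl}propanoate (formed as lithium alkoxide) | COC(=O)[C@@H](C)[C@@H]1CC=C(C)[C@H](OCc2ccc(OC)cc2)[C@@H]1O | intermediate
14 | (3S,3aS,7S,7aR)-7-[(4-methoxybenzyl)oxy]-3,6-dimethyl-3a,4,7,7a-tetrahydro-1-benzofuran-2(3H)-one (cis-fused, methyl exo) | C[C@@H]1C(=O)O[C@H]2[C@@H](OCc3ccc(OC)cc3)C(C)=CC[C@@H]12 | intermediate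
15 | 3-bromo derivative of 14, bromine on the convex face cis to H-3a | C[C@@]1(Br)C(=O)O[C@H]2[C@@H](OCc3ccc(OC)cc3)C(C)=CC[C@@H]12 | intermediate
16 | (3aS,7S,7aR)-7-[(4-methoxybenzyl)oxy]-6-methyl-3-methylidene-3a,4,7,7a-tetrahydro-1-benzofuran-2(3H)-one | C=C1C(=O)O[C@H]2[C@@H](OCc3ccc(OC)cc3)C(C)=CC[C@@H]12 | intermediate
17 | lactol of 16 (anomers) | C=C1C(O)O[C@H]2[C@@H](OCc3ccc(OC)cc3)C(C)=CC[C@@H]12 | intermediate
18 | (1R,2S,6S)-6-[(3S)-3-hydroxyhexa-1,5-dien-2-yl]-2-[(4-methoxybenzyl)oxy]-3-methylcyclohex-3-en-1-ol | C=C([C@H](CC=C)O)[C@@H]1CC=C(C)[C@H](OCc2ccc(OC)cc2)[C@@H]1O | intermediate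
19 | bis-angelate of 18 | C=C([C@H](CC=C)OC(=O)/C(C)=C\C)[C@@H]1CC=C(C)[C@H](OCc2ccc(OC)cc2)[C@@H]1OC(=O)/C(C)=C\C | intermediate
20 | prenyl bis-angelate (C10=C11 installed) | C=C([C@H](CC=C(C)C)OC(=O)/C(C)=C\C)[C@@H]1CC=C(C)[C@H](OCc2ccc(OC)cc2)[C@@H]1OC(=O)/C(C)=C\C | intermediate
21 | (1R,2S,6S,8S)-1,8-bis(angeloyloxy)bisabola-3,7(14),10-trien-2-ol | C=C([C@H](CC=C(C)C)OC(=O)/C(C)=C\C)[C@@H]1CC=C(C)[C@H](O)[C@@H]1OC(=O)/C(C)=C\C | intermediate
22 | (1R,2R,3R,4S,6S,8S)-1,8-bis(angeloyloxy)-3,4-epoxybisabola-7(14),10-dien-2-ol | C=C([C@H](CC=C(C)C)OC(=O)/C(C)=C\C)[C@@H]1C[C@@H]2O[C@]2(C)[C@H](O)[C@@H]1OC(=O)/C(C)=C\C | intermediate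
23 | CNP0235377.1 | C=C([C@H](C[C@H]1OC1(C)C)OC(=O)/C(C)=C\C)[C@@H]1C[C@@H]2O[C@]2(C)[C@H](O)[C@@H]1OC(=O)/C(C)=C\C | target

## Step count

Total step count: 15.
Longest linear sequence: 13 steps (steps 1–3 and 6–15).

## Steps most likely to fail

**Step 6.** Several things may go wrong:
- the silyl group may be lost from C4 before ring closure;
- closure may occur in the Robinson mode;
- 5 may enolise partly towards C2;
- the alkene may drift into conjugation during the quench.

The fallback sets out from 5 and makes the two bonds separately by known reactions. The lithium enolate of 5 is alkylated with (Z)-1-bromo-3-iodobut-2-ene to give methyl (2S,3S)-3-[(2Z)-3-iodobut-2-en-1-yl]-5-[(4-methoxybenzyl)oxy]-2-methyl-4-oxopentanoate F1. The ring is then closed at the more acidic C2 by intramolecular ketone α-alkenylation with zerovalent palladium (Pd(PPh3)4, KOt-Bu, THF). This comes back to the route at 12.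

**Step 7.** Facial selectivity may be poor in the preceding dienolate protonation or in the hydride delivery, so that C2 epimers are carried into the lactone.

The fallback sets out from 14 (as the C2 epimer mixture) and sets C2 afresh:
- DDQ gives the hydroxy lactone F2.
- Dess–Martin oxidation gives the conjugated enone lactone F3, whose C1 centre is held by the cis ring fusion.
- Luche reduction (NaBH4, CeCl3·7H2O) from the convex face gives the 7S allylic alcohol F4.
- 4-Methoxybenzyl trichloroacetimidate with catalytic acid comes back to the route at 14.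

**Step 11.** The angelate may isomerise from Z to E (tiglate) under forcing acylation, and the axial C1–OH may be acylated only partly.

The fallback sets out from 18 and builds the Z alkenes on the esters. Carbodiimide esterification with 2-[bis(2,2,2-trifluoroethoxy)phosphoryl]propanoic acid gives the bis(phosphonopropanoate) F5. Still–Gennari olefination with acetaldehyde (KN(SiMe3)2, 18-crown-6, THF, −78 °C) then comes back to the route at 19.

## Further compounds

F1 | step 6 | methyl (2S,3S)-3-[(2Z)-3-iodobut-2-en-1-yl]-5-[(4-methoxybenzyl)oxy]-2-methyl-4-oxopentanoate | COC(=O)[C@@H](C)[C@H](C/C=C(/C)I)C(=O)COCc1ccc(OC)cc1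
F2 | step 7 | (3S,3aS,7aR)-7-hydroxy-3,6-dimethyl-3a,4,7,7a-tetrahydro-1-benzofuran-2(3H)-one (C7 epimers) | C[C@@H]1C(=O)O[C@H]2C(O)C(C)=CC[C@@H]12
F3 | step 7 | (3S,3aS,7aR)-3,6-dimethyl-3,3a,4,7a-tetrahydro-1-benzofuran-2,7-dione | C[C@@H]1C(=O)O[C@H]2C(=O)C(C)=CC[C@@H]12
F4 | step 7 | (3S,3aS,7S,7aR)-7-hydroxy-3,6-dimethyl-3a,4,7,7a-tetrahydro-1-benzofuran-2(3H)-one | C[C@@H]1C(=O)O[C@H]2[C@@H](O)C(C)=CC[C@@H]12
F5 | step 11 | 1,8-bis{2-[bis(2,2,2-trifluoroethoxy)phosphoryl]propanoate} of 18 | C=C([C@H](CC=C)OC(=O)C(C)P(=O)(OCC(F)(F)F)OCC(F)(F)F)[C@@H]1CC=C(C)[C@H](OCc2ccc(OC)cc2)[C@@H]1OC(=O)C(C)P(=O)(OCC(F)(F)F)OCC(F)(F)F
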